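The vessel starts with X, J and L together. X has three ways out: it takes J, it takes L, or it pairs with itself to X2. What takes L ends as X.L and what pairs ends as X2, while what takes J can go on to L.X.J.

common to all: X 20 mM; J 24.0 mM; time 8.0 min

| run | L |
|---|---|
| epsilon | 10.0 mM |
| delta | 30.0 mM |
| alpha | 100 mM |
| theta | 250 mM |

    X + L → X.L (k1 = 0.0735 M⁻¹ s⁻¹)
    2 X → X2 (k2 = 0.0600 M⁻¹ s⁻¹)
    X + J → X.J (k3 = 0.723 M⁻¹ s⁻¹)
    L + X.J → L.X.J (k4 = 0.232 M⁻¹ s⁻¹)

- in percentages every species weighs as the X in it: one X2 counts as two
- a doubled species enters its step squared and goes two at a time
- "hardly changes" means that all values lie within two and a half points (for a concentration: within two and a half percent of the largest)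
- run time (epsilon): 8.0 min

1. amount of L.X.J at the end, in percent of the X charged for epsilon, delta, alpha, theta, in this order
2. the course of these numbers from the first flask to the last (hardly changes / falls all the way / rises, then falls / falls, then rises / rises all the way)

I reckon theta through first. At the charges X goes to J at 1.04 min⁻¹ and to L at 1.10 min⁻¹, so of what goes these two ways 48.6% takes J. This part, the rate to J over the rate to J and L together, is the branch share φ, and I carry it. With kJ for X + J and kL for X + L:

φ = kJ cJ / (kJ cJ + kL cL)

In theta X halves in 19.4 s and X.J under L in 12.0 s, both far shorter than the 8.0 min allowed , so I count what φ sends to J as L.X.J. At this share the part of its charge that J gives up, 40.5%, is larger than the 8.00% that L gives up at most, so φ sinks as the run goes, and its start value is my bound from above.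

For the bound from below I put the answer back, holding cL at its charge:

first round: cJ = cB − φ cX = 14.3 mM, φ′ = 36.0%

second round, with the mean 42.3%: cJ = 15.5 mM, φ″ = 38.0%

The pairing of X with itself takes 6.29% of X at the start, and that share falls with cX. This lowers the bound to 35.6%. I commit to the middle of the bracket, 42.1%.

For the other flasks I take a ceiling: φ at the charges, times the capture of X.J by L at its charge, and no more than cL/cX. That gives 50.0% for epsilon, 85.6% for delta and 70.2% for alpha, so I expect a rise, then a fall.

The forecast gives 33%, 64%, 60% and 42%, rises, then falls, holding that “L takes X directly to X.L in competition with J”, and its theta value lies inside my bracket .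

The flask gives 31.6%, 63.6%, 61.0% and 42.6%: it rises, then falls, and theta's value lies inside the bracket . In theta, X.J stands at 0% of the X charged at 8.00 min, and a tenfold time leaves L.X.J where it is. That reading is 0.877 of φ for theta. For alpha, φ at the charges is 70.2%, and the same ratio makes it 61.6%. Alpha reads 61.0%, with 0.0907% of the X charged as X.J at 8.00 min.

The numbers were drawn at random within sensible limits; the flask was simulated.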